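A one-step world is easy: substrate meets reagent and each meeting gives product. Here double product takes two reagent units per substrate, by way of a first product.

common to all: substrate 0.20 M

| charge | reagent | remark | time |
|---|---|---|---|
| theta | 0.11 M | run made earlier |  |
| epsilon | 0.36 M | run made earlier |  |
| autumn | 0.0800 M |  | 60 min |
| midnight | 0.300 M |  | 15 min |

- theta (time / min: double product / %, substrate / %): 1.33: 0.4, 89.1; 2.50: 1.3, 78.2; 4.00: 3.7, 73.8; 5.00: 6.1, 69.8; 6.00: 7.2, 65.9; 8.00: 8.4, 62.6
- epsilon (time / min: double product / %, substrate / %): 0.500: 1.9, 82.8; 1.33: 9.5, 63.5; 2.50: 19.5, 46.1; 4.00: 32.1, 34.1; 6.00: 41.4, 26.3; 8.00: 50.3, 19.5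

(standard deviation of a reading: 1 percentage point)

- which of the two ends with the higher amount of double product, in percent of the substrate charged ("neither" if they lie within 2 percentage points) (autumn / midnight / neither)
- double product at the end, in percent of the substrate charged, autumn
- double product at the end, in percent of the substrate charged, midnight

- a reading or a percentage of double product counts all its forms, free or not

Two extremes can be solved in the head, with u equivalents of reagent taken up per substrate. If the second step is far faster than the first, double product is u/2: 20.0% in autumn, 75.0% in midnight. If it is far slower, double product is what exceeds one equivalent: 0% in autumn, 50.0% in midnight.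

The zero of the scale lies between them, at equal constants, the symmetric case. With a fraction s of substrate left and x = ln(1/s), double product is 1 − s(1 + x). Theta's last substrate reading gives 8.08% against 8.4% read, and epsilon's gives 48.6% against 50.3%, so the readings sit near that zero.

Epsilon's early substrate loss reads as a reagent lifetime near 5.27 min, shorter than autumn's 60 min, so autumn's whole charge, u = 0.400, counts as taken up. Then x ≈ u + u^3/6, which gives 6.44%: this is the symmetric share, the double product of equal steps for the reagent taken up.

Midnight is bound by time. At equal substrate left, epsilon's reagent exceeds midnight's by a factor growing from 1.20 to 2.44 at its last reading, and midnight's time exceeds that reading's by 1.88. So the reckoning here puts midnight near epsilon's last point, at about 48.6%.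

The forecast, holding that “reagent is exhausted well before 60 min”, names midnight, with 6.5% (5% to 8.5%) for autumn and 52% (47% to 57%) for midnight, above the reckoning here.

The flask gives 6.79% in autumn and 53.0% in midnight.

    substrate + reagent → first product (k = 1.10 M⁻¹ min⁻¹)
    reagent + first product → double product (k = 1.21 M⁻¹ min⁻¹)
    crystals ⇌ double product, rate k3*(cs3 - [double product]) while solid is left; crystals form when [double product] > cs3 (solubility = 39.0 mM, k = 6.83 min⁻¹)
    substrate → decomposition product (k = 4.70 × 10⁻⁵ min⁻¹)

In midnight the first step had half of its turnover up to 15 min behind it by 1.95 min, and the second had 74% of its own by 7.50 min, with reagent then at 25.8% of its charge. Autumn's 6.79% stands above its symmetric share of 6.44%, and the second constant exceeds the first.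

In a neighbour flask, midnight with 0.12 M of reagent, u = 0.600 gives a symmetric share of 13.4%. That flask ends at 12.8%, with 4.43% of its reagent left.

Readings and results are calculated with constants of no real substance.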